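Counted in moles of product per mole of reagent charged, the east flask on this bench has stopped at a modest return.

common to all: reagent 0.435 M; free catalyst 1.3 mM
- east: substrate 0.29 M; the very flask that is asked about, followed so far
- south-west: substrate 0.19 M; run made earlier
- flask: substrate 0.29 M; time 80 min

| run | time / min | product / % | substrate / % |
|---|---|---|---|
| east | 2.50 | 24.6 | 76.8 |
| east | 8.00 | 48.4 | 50.2 |
| east | 15.0 | 58.9 | 40.1 |
| east | 20.0 | 62.5 | 37.6 |
| east | 30.0 | 62.8 | 35.4 |
| east | 40.0 | 63.8 | 36.1 |
| east | 50.0 | 62.4 | 35.5 |
| south-west | 0.250 | 4.3 | 95.7 |
| south-west | 0.417 | 7.3 | 94.4 |
| south-west | 0.667 | 10.3 | 88.7 |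
| south-west | 0.833 | 13.5 | 86.4 |
| south-west | 1.33 | 19.0 | 81.6 |
| south-west | 2.00 | 25.7 | 72.4 |
| south-west | 3.00 | 35.4 | 64.5 |

(each reading ± 1 percentage point)

- autumn: change nothing and wait 80 min more
- summer: at 80 min add reagent, 50.0% of the amount charged, then wait 80 min
- dawn: at 80 min add free catalyst, 50.0% of the amount charged, then wait 80 min
- winter: at 80 min take out 90% of the product then present, then wait 80 min

- what is taken out of product is counted as made
- additions bring no volume worth counting

1. product, in percent of the substrate first charged, at 80 min
2. the remedy with the largest gain of product, or "none" below 2 percentage points (autumn / summer / dawn / winter / none)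
3. product present, with what was taken out counted in, in percent of the substrate first charged, after dawn
4. product present, with what was taken out counted in, in percent of the substrate first charged, after winter

From 30.0 min on, the product readings of the east flask average 63.0%, with 35.7% substrate beside them. That makes c(product) 0.183 M. It gives 0.420 as the reagent share, c(product) at the stop over c(reagent) as charged. An even split of reagent between product and whatever else takes it would read 0.5, and the east flask lies a little below that.

The early rates are 0.0285 M/min in the east run and 0.0244 M/min in the south-west run. Their ratio stays below the ratio of the substrate charges, so I don't expect substrate to set the pace. Reagent isn't read, so my bet is unproven: the east flask stopped for lack of reagent, and the other 0.580 of it left by a side path.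

When you come at 80 min, expect 63.0% product in the east flask. Don't add free catalyst and don't take product out, since I expect neither to gain anything. Add reagent: at the same share, 50.0% more should bring 31.5% of the substrate charged, which is less than the substrate there.

The forecast gives 63%, winter as best, 63.2% after dawn and 81% after winter: “I read this as equilibrium with a live catalyst”. We part on best and on winter.

The simulation gives 63.1%, and summer as best with a gain of 37 percentage points, against 0 points for dawn and 0 points for winter. That leaves 63.1% after dawn and 63.1% after winter.

    reagent + free catalyst → catalyst intermediate A (k = 2.50 /M/s)
    catalyst intermediate A ⇌ catalyst intermediate B (K = 17.0, k = 38.0 /s)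
    substrate + catalyst intermediate B → catalyst intermediate C (k = 4.70 /M/s)
    catalyst intermediate C → free catalyst + product (k = 3.70 /s)
    2 reagent → homo dimer (k = 0.00840 /M/s)

At 80.0 min reagent, the limiting reagent, stands at 0% in the east flask. Product holds the 0.420 as read, and homo dimer at 0.126 M, two reagent each, holds 0.579. The summer gain of 37 points is as large as the 37% substrate left in the east flask, which is 0.492 per mole added, above my share. In the neighbour flask with 0.49 M substrate, the share gives 37.3% product, and that flask stores 39.8%. The east flask is at rest: at 800 min it holds 63.1% product and 36.9% substrate.

The readings stem from a simulated flask for an exercise.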